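**Retrosynthetic overview**
- Last bond: the aryl–CH2–aryl bridge. The ortho-quinone methide released from a ring-A Mannich base is trapped by the acetonide-protected ring-B fragment, and the acetonide is hydrolysed in the same pot.
- Key bond: ring B–CH2 of the side chain, made by a light-driven C–H alkylation of unprotected phloroacetophenone dianion with a chiral primary iodide (proposed new photochemical step).
- The iodide carries the only stereocenter. It comes from methyl (S)-isopropylideneglycerate (L-serine pool) by MeMgBr addition, acetonide transposition and Appel iodination.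
- Ring A comes from the same phloroacetophenone by C-methylation, 4-O-methylation and aminomethylation.
- Ring order: both benzene rings are bought intact and no carbocycle is built. The only ring made is the temporary tetramethyldioxolane (step 2), opened in the last step.

Assumption: the single stereocenter is read from the SMILES as (S); the glycerate ester (S form) and 2',4',6'-trihydroxyacetophenone are taken as commercial.

**Route**

Step 1
Reactants: 1 methyl (4S)-2,2-dimethyl-1,3-dioxolane-4-carboxylate
Product: 2 2-[(4S)-2,2-dimethyl-1,3-dioxolan-4-yl]propan-2-ol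
Conditions: MeMgBr (3.0 equiv), THF, 0 °C to rt; aq. NH4Cl
Reagents that add atoms: methylmagnesium bromide, C[Mg]Br
Why: Double Grignard addition to the ester gives the tertiary carbinol, and the bought α-alkoxy stereocenter is untouched because addition outruns enolisation at 0 °C.

Step 2
Reactants: 2 2-[(4S)-2,2-dimethyl-1,3-dioxolan-4-yl]propan-2-ol
Product: 3 [(4S)-2,2,5,5-tetramethyl-1,3-dioxolan-4-yl]methanol
Conditions: CSA (5 mol%), 4 Å MS, CH2Cl2, rt; Et3N quench
Reagents that add atoms: none
Why: Acid-catalysed acetonide migration (intramolecular transketalisation) under thermodynamic control is expected to favour the gem-dimethyl-stabilised, more substituted dioxolane with the free primary hydroxyl (the six-membered isomer suffers syn-axial methyls), and only acetal C–O bonds break, so the stereocenter is retained.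

Step 3
Reactants: 3 [(4S)-2,2,5,5-tetramethyl-1,3-dioxolan-4-yl]methanol
Product: 4 (4R)-4-(iodomethyl)-2,2,5,5-tetramethyl-1,3-dioxolane
Conditions: I2, PPh3, imidazole, toluene, 70 °C
Reagents that add atoms: iodine, II
Why: Appel (Garegg–Samuelsson) iodination displaces the primary alkoxyphosphonium at CH2 only, so the stereocenter keeps its geometry (the descriptor changes to R only because CH2I outranks the ring carbon).

Step 4
Reactants: 4 (4R)-4-(iodomethyl)-2,2,5,5-tetramethyl-1,3-dioxolane, 5 1-(2,4,6-trihydroxyphenyl)ethanone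
Product: 6 1-[2,4,6-trihydroxy-3-{[(4S)-2,2,5,5-tetramethyl-1,3-dioxolan-4-yl]methyl}phenyl]ethanone
Conditions: 5 (3.0 equiv) premixed with KOt-Bu (5.9 equiv) in degassed DMSO, then 4 (1.0 equiv), 365 nm LED, 25 °C, Ar; pH 4 buffer work-up
Reagents that add atoms: none
Why: Proposed new method: the phloroacetophenone dianion absorbs at 365 nm and acts as its own photoreductant, the excited dianion (or its halogen-bonded donor–acceptor complex with 4) passing one electron into the C–I σ* bond, which fragments to iodide and the primary radical •CH2–dioxolane; this radical bonds to the free, most electron-rich ring carbon either by radical–anion coupling (the dienone ketyl radical anion then hands its electron to the next molecule of 4, an SRN1 chain) or by recombination with the persistent phloroglucinoxyl radical, and tautomerisation restores the arene; no bond at the stereocenter is made or broken and a β-alkoxy radical does not fragment, so the bought configuration is carried through (descriptor S in 6); premixing leaves no free tert-butoxide (no E2), excess 5 limits dialkylation, and slow dark SN2 C-alkylation would give the same product; closest known reaction type: photostimulated SRN1 C-alkylation of naphthoxide and enolate anions with neopentyl-type alkyl iodides and excited-phenolate perfluoroalkylation, neither shown for unprotected acylphloroglucinols or β-alkoxy primary iodides.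

Step 5
Reactants: 5 1-(2,4,6-trihydroxyphenyl)ethanone
Product: 7 1-(2,4,6-trihydroxy-3-methylphenyl)ethanone
Conditions: NaOMe (2.0 equiv), MeI (1.0 equiv), MeOH, 0 °C to rt
Reagents that add atoms: iodomethane, CI
Why: Classical C-methylation of the phloroglucinolate (enolate-like carbon alkylation) at one of the two equivalent ring carbons, with limiting MeI to hold back dimethylation.

Step 6
Reactants: 7 1-(2,4,6-trihydroxy-3-methylphenyl)ethanone
Product: 8 1-(2,6-dihydroxy-4-methoxy-3-methylphenyl)ethanone
Conditions: Me2SO4 (1.0 equiv), K2CO3 (1.0 equiv), acetone, rt to 40 °C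
Reagents that add atoms: dimethyl sulfate, COS(=O)(=O)OC
Why: Williamson O-methylation goes to the 4-OH, which is the most acidic (para to acetyl) and the only one not hydrogen-bonded to the carbonyl.

Step 7
Reactants: 8 1-(2,6-dihydroxy-4-methoxy-3-methylphenyl)ethanone
Product: 9 1-{3-[(dimethylamino)methyl]-2,6-dihydroxy-4-methoxy-5-methylphenyl}ethanone
Conditions: Me2N=CH2+ I− (1.05 equiv), Et3N (1.1 equiv), CH2Cl2, 0 °C to rt
Reagents that add atoms: N,N-dimethylmethyleneiminium iodide (Eschenmoser's salt), C=[N+](C)C.[I-]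
Why: Phenolic Mannich aminomethylation with a preformed iminium ion occurs at the only free ring carbon.

Step 8
Reactants: 9 1-{3-[(dimethylamino)methyl]-2,6-dihydroxy-4-methoxy-5-methylphenyl}ethanone, 6 1-[2,4,6-trihydroxy-3-{[(4S)-2,2,5,5-tetramethyl-1,3-dioxolan-4-yl]methyl}phenyl]ethanone
Product: 12 target CNP0353610.1, via ring-A ortho-quinone methide 10 (not isolated), via acetonide-protected dimer 11 (not isolated)
Conditions: 9 (1.2 equiv), 6 (1.0 equiv), 1,4-dioxane, 90 °C, N2 sweep; evaporate; then Amberlyst-15 (H+ form), MeOH/H2O 9:1, 40 °C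
Reagents that add atoms: none
Why: Heating expels Me2NH from 9 (retro-Mannich) to give ortho-quinone methide 10, which the only free ring carbon of 6 captures in a Michael-type Friedel–Crafts C-alkylation to give 11, and the acidic resin then hydrolyses the acetonide at the acetal carbon only, leaving the (S) stereocenter unchanged.

**Compound list**
1 | methyl (4S)-2,2-dimethyl-1,3-dioxolane-4-carboxylate | COC(=O)[C@@H]1COC(C)(C)O1 | starting material
2 | 2-[(4S)-2,2-dimethyl-1,3-dioxolan-4-yl]propan-2-ol | CC(C)(O)[C@@H]1COC(C)(C)O1 | intermediate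
3 | [(4S)-2,2,5,5-tetramethyl-1,3-dioxolan-4-yl]methanol | OC[C@@H]1OC(C)(C)OC1(C)C | intermediate
4 | (4R)-4-(iodomethyl)-2,2,5,5-tetramethyl-1,3-dioxolane | IC[C@@H]1OC(C)(C)OC1(C)C | intermediate
5 | 1-(2,4,6-trihydroxyphenyl)ethanone (phloroacetophenone) | CC(=O)c1c(O)cc(O)cc1O | starting material
6 | 1-[2,4,6-trihydroxy-3-{[(4S)-2,2,5,5-tetramethyl-1,3-dioxolan-4-yl]methyl}phenyl]ethanone | CC(=O)c1c(O)cc(O)c(C[C@@H]2OC(C)(C)OC2(C)C)c1O | intermediate
7 | 1-(2,4,6-trihydroxy-3-methylphenyl)ethanone | CC(=O)c1c(O)cc(O)c(C)c1O | intermediate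
8 | 1-(2,6-dihydroxy-4-methoxy-3-methylphenyl)ethanone | COc1cc(O)c(C(C)=O)c(O)c1C | intermediate
9 | 1-{3-[(dimethylamino)methyl]-2,6-dihydroxy-4-methoxy-5-methylphenyl}ethanone | COc1c(C)c(O)c(C(C)=O)c(O)c1CN(C)C | intermediate
10 | 2-acetyl-3-hydroxy-5-methoxy-4-methyl-6-methylidenecyclohexa-2,4-dien-1-one (ring-A ortho-quinone methide) | C=C1C(=O)C(C(C)=O)=C(O)C(C)=C1OC | intermediate
11 | 1-[3-({3-acetyl-2,4,6-trihydroxy-5-{[(4S)-2,2,5,5-tetramethyl-1,3-dioxolan-4-yl]methyl}phenyl}methyl)-2,6-dihydroxy-4-methoxy-5-methylphenyl]ethanone | COc1c(C)c(O)c(C(C)=O)c(O)c1Cc1c(O)c(C[C@@H]2OC(C)(C)OC2(C)C)c(O)c(C(C)=O)c1O | intermediate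
12 | 1-[3-({3-acetyl-2,4,6-trihydroxy-5-[(2S)-2,3-dihydroxy-3-methylbutyl]phenyl}methyl)-2,6-dihydroxy-4-methoxy-5-methylphenyl]ethanone (CNP0353610.1) | COc1c(C)c(O)c(C(C)=O)c(O)c1Cc1c(O)c(C[C@H](O)C(C)(C)O)c(O)c(C(C)=O)c1O | target

**Totals**
Total step count: 8. Longest linear sequence: 5 (steps 1, 2, 3, 4, 8).

**Three steps most likely to fail**

Step 4 (the proposed new step). Initiation may be inefficient (excited-state proton transfer in the ortho-hydroxyacetophenone chromophore), or the radical may be reduced rather than captured. The fallback uses known chemistry, sets out from 5 and 4, and comes back at 6. Perbenzylation of 5 (BnBr, K2CO3, DMF, 60 °C) gives 1-[2,4,6-tris(benzyloxy)phenyl]ethanone F3. Bromination with NBS in MeCN at 0 °C gives 1-[2,4,6-tris(benzyloxy)-3-bromophenyl]ethanone F4. The established silyl-radical nickel/photoredox cross-electrophile coupling of F4 with iodide 4 (NiCl2·glyme, 4,4'-di-tert-butyl-2,2'-bipyridine, [Ir{dF(CF3)ppy}2(dtbbpy)]PF6, (Me3Si)3SiH, Na2CO3, DME, 450 nm) gives 1-[2,4,6-tris(benzyloxy)-3-{[(4S)-2,2,5,5-tetramethyl-1,3-dioxolan-4-yl]methyl}phenyl]ethanone F5. Hydrogenolysis (H2, 10% Pd/C, EtOAc) returns 6. The doubly ortho-substituted bromide F4 is a demanding substrate for this coupling.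

Step 2. The acetonide equilibrium may not lie far enough toward 3; this preference is argued from substituent effects, not from a known measurement. The fallback sets out from 2 and comes back at 4, bypassing 3. Hydrolysis of 2 (80% aq. AcOH, 40 °C) gives (2S)-3-methylbutane-1,2,3-triol F1. Primary-selective Appel iodination (I2, PPh3, imidazole, THF, 0 °C) gives (2R)-1-iodo-3-methylbutane-2,3-diol F2. Ketalisation of the remaining diol (2,2-dimethoxypropane, PPTS, CH2Cl2) gives 4.

Step 8. The quinone methide 10 may oligomerise, the amine-rich hot medium may exchange the methylene bridge between rings, or the acid may cyclise the side chain onto a phenol. The fallback reverses the roles of the two rings, sets out from 6 and 8, and comes back at 11. Aminomethylation of 6 (Eschenmoser's salt, Et3N, CH2Cl2) gives 1-[3-[(dimethylamino)methyl]-2,4,6-trihydroxy-5-{[(4S)-2,2,5,5-tetramethyl-1,3-dioxolan-4-yl]methyl}phenyl]ethanone F6. Heating F6 with excess 8 in dioxane releases 4-acetyl-3,5-dihydroxy-6-methylidene-2-{[(4S)-2,2,5,5-tetramethyl-1,3-dioxolan-4-yl]methyl}cyclohexa-2,4-dien-1-one F7, which the single free carbon of the cheap monomer 8 traps to give 11. The same resin treatment then gives 12.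

**Further compounds**
F1 | step 2 | (2S)-3-methylbutane-1,2,3-triol | OC[C@H](O)C(C)(C)O
F2 | step 2 | (2R)-1-iodo-3-methylbutane-2,3-diol | IC[C@H](O)C(C)(C)O
F3 | step 4 | 1-[2,4,6-tris(benzyloxy)phenyl]ethanone | CC(=O)c1c(OCc2ccccc2)cc(OCc2ccccc2)cc1OCc1ccccc1
F4 | step 4 | 1-[2,4,6-tris(benzyloxy)-3-bromophenyl]ethanone | CC(=O)c1c(OCc2ccccc2)cc(OCc2ccccc2)c(Br)c1OCc1ccccc1
F5 | step 4 | 1-[2,4,6-tris(benzyloxy)-3-{[(4S)-2,2,5,5-tetramethyl-1,3-dioxolan-4-yl]methyl}phenyl]ethanone | CC(=O)c1c(OCc2ccccc2)cc(OCc2ccccc2)c(C[C@@H]2OC(C)(C)OC2(C)C)c1OCc1ccccc1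
F6 | step 8 | 1-[3-[(dimethylamino)methyl]-2,4,6-trihydroxy-5-{[(4S)-2,2,5,5-tetramethyl-1,3-dioxolan-4-yl]methyl}phenyl]ethanone | CC(=O)c1c(O)c(CN(C)C)c(O)c(C[C@@H]2OC(C)(C)OC2(C)C)c1O
F7 | step 8 | 4-acetyl-3,5-dihydroxy-6-methylidene-2-{[(4S)-2,2,5,5-tetramethyl-1,3-dioxolan-4-yl]methyl}cyclohexa-2,4-dien-1-one | C=C1C(=O)C(C[C@@H]2OC(C)(C)OC2(C)C)=C(O)C(C(C)=O)=C1O
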